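## Retrosynthetic overview

1. Target 12 ← hydrogenolysis of monobenzyl ether 11 (the phenol of unit A is masked as a benzyl ether).
2. 11 ← unit B C2–unit C C4 bond by a proposed acid-catalysed dealkoxylative arylation of quinol ether 8 with the para C–H of 8-methoxynaphthalen-1-ol 2.
3. 8 ← oxidative dearomatisation of binaphthol 7 ← Suzuki–Miyaura coupling (unit A C2–unit B C4) of boronate 5 with 4-bromonaphthol 6.
4. 5 and 6 ← ortho- and para-bromination of 2 ← mono-methylation of naphthalene-1,8-diol 1.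
5. No ring is built: all three naphthalenes come intact from 1, and the biaryl bonds are made in the order A–B, then B–C.

Assumption: the target SMILES has no stereodescriptors and both biaryl axes (a 1-naphthyl joined to an aryl with one ortho OH) rotate freely at room temperature, so the target is made as one achiral compound and no stereocontrol is needed.

## Route

Step 1
Reactants: 1 naphthalene-1,8-diol
Product: 2 8-methoxynaphthalen-1-ol
Conditions: MeI (1.1 equiv), K2CO3 (1.1 equiv), acetone, reflux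
Reagents that add atoms: iodomethane, CI
Why: Williamson ether synthesis; after the first methylation the remaining OH is hydrogen-bonded to the peri methoxy oxygen and much less acidic, so the reaction stops at the mono-ether.

Step 2
Reactants: 2 8-methoxynaphthalen-1-ol
Product: 3 2-bromo-8-methoxynaphthalen-1-ol
Conditions: NBS (1.0 equiv), i-Pr2NH (10 mol%), CH2Cl2, 0 °C to rt
Reagents that add atoms: N-bromosuccinimide, O=C1CCC(=O)N1Br
Why: Amine-mediated electrophilic aromatic bromination; the N-bromoamine is delivered through a hydrogen bond to the phenolic OH, so bromine enters ortho (C2) on the hydroxylated ring.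

Step 3
Reactants: 3 2-bromo-8-methoxynaphthalen-1-ol
Product: 4 1-(benzyloxy)-2-bromo-8-methoxynaphthalene
Conditions: BnBr (1.2 equiv), K2CO3 (2 equiv), DMF, 60 °C
Reagents that add atoms: benzyl bromide, BrCc1ccccc1
Why: Williamson ether synthesis on the naphthoxide; the benzyl ether survives palladium coupling, the trivalent iodine oxidant and the acid of step 8, and is removed by hydrogenolysis at the end.

Step 4
Reactants: 4 1-(benzyloxy)-2-bromo-8-methoxynaphthalene
Product: 5 2-[1-(benzyloxy)-8-methoxynaphthalen-2-yl]-4,4,5,5-tetramethyl-1,3,2-dioxaborolane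
Conditions: B2pin2 (1.2 equiv), PdCl2(dppf) (5 mol%), KOAc (3 equiv), 1,4-dioxane, 90 °C
Reagents that add atoms: bis(pinacolato)diboron, CC1(C)OB(OC1(C)C)B1OC(C)(C)C(C)(C)O1
Why: Miyaura borylation (oxidative addition to zerovalent palladium, acetate-assisted transmetalation, reductive elimination); the benzyl and methyl ethers are inert.

Step 5
Reactants: 2 8-methoxynaphthalen-1-ol
Product: 6 4-bromo-8-methoxynaphthalen-1-ol
Conditions: NBS (1.0 equiv), MeCN, −20 °C to 0 °C
Reagents that add atoms: N-bromosuccinimide, O=C1CCC(=O)N1Br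
Why: Electrophilic aromatic bromination without amine in polar MeCN goes para to the free OH (C4), the most electron-rich and least hindered carbon of the far more activated hydroxylated ring.

Step 6
Reactants: 5 2-[1-(benzyloxy)-8-methoxynaphthalen-2-yl]-4,4,5,5-tetramethyl-1,3,2-dioxaborolane; 6 4-bromo-8-methoxynaphthalen-1-ol
Product: 7 4-[1-(benzyloxy)-8-methoxynaphthalen-2-yl]-8-methoxynaphthalen-1-ol
Conditions: Pd(OAc)2 (3 mol%), SPhos (6 mol%), K3PO4 (3 equiv), toluene/H2O 10:1, degassed, 80 °C
Reagents that add atoms: none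
Why: Suzuki–Miyaura coupling; SPhos-ligated palladium inserts into the electron-rich naphthyl bromide even as its phenoxide and couples the mono-ortho-substituted boronate, forming the unit A C2–unit B C4 bond.

Step 7
Reactants: 7 4-[1-(benzyloxy)-8-methoxynaphthalen-2-yl]-8-methoxynaphthalen-1-ol
Product: 8 4-[1-(benzyloxy)-8-methoxynaphthalen-2-yl]-4,8-dimethoxynaphthalen-1(4H)-one (racemic)
Conditions: PhI(OAc)2 (1.05 equiv), MeOH/CH2Cl2 3:1, 0 °C, 15 min
Reagents that add atoms: methanol, CO
Why: Oxidative dearomatisation of a para-substituted naphthol by a trivalent iodine reagent; only the free naphthol binds iodine and methanol adds at the para carbon C4, giving the quinol ether as a racemate whose stereocenter is erased in step 8.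

Step 8
Reactants: 8 4-[1-(benzyloxy)-8-methoxynaphthalen-2-yl]-4,8-dimethoxynaphthalen-1(4H)-one (racemic); 2 8-methoxynaphthalen-1-ol
Product: 11 4-[1-(benzyloxy)-8-methoxynaphthalen-2-yl]-2-(4-hydroxy-5-methoxynaphthalen-1-yl)-8-methoxynaphthalen-1-ol, via naphthoxenium cation 9 (not isolated), via keto tautomer 10 (not isolated)
Conditions: 2 (1.5 equiv), (PhO)2P(O)OH (10 mol%), HFIP/CH2Cl2 4:1, −20 °C to 0 °C
Reagents that add atoms: none
Why: Proposed new method: acid and HFIP ionise the tertiary, doubly benzylic C4–OMe bond of 8 to the aryl-stabilised cation 9, whose C4 is shielded by the peri hydrogen and the ortho-benzyloxy aryl group, so the para carbon C4 of naphthol 2 (its oxygen is tied up by the internal OH···OMe bond and by HFIP) attacks C2 in SN2′ fashion and the resulting dienone 10 tautomerises irreversibly to the naphthol; because no oxidant is present, the two near-identical naphthols cannot homo-couple and only the ortho–para linkage forms. The closest known reaction type is the acid-promoted SN2′ arylation of quinone monoacetals by electron-rich arenes, which has not been shown for a 4-aryl quinol ether of the naphthalene series with a free 1-naphthol as carbon nucleophile.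

Step 9
Reactants: 11 4-[1-(benzyloxy)-8-methoxynaphthalen-2-yl]-2-(4-hydroxy-5-methoxynaphthalen-1-yl)-8-methoxynaphthalen-1-ol
Product: 12 2-(4-hydroxy-5-methoxynaphthalen-1-yl)-4-(1-hydroxy-8-methoxynaphthalen-2-yl)-8-methoxynaphthalen-1-ol
Conditions: H2 (1 atm), Pd/C (10 wt%), EtOAc/MeOH 1:1, rt, work-up under argon
Reagents that add atoms: none
Why: Hydrogenolysis of the aryl benzyl ether on palladium; methyl ethers, free naphthols and the naphthalene rings are untouched at 1 atm and rt, and no stereocenter or stable axis needs control.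

## Compound list

1 | naphthalene-1,8-diol | Oc1cccc2cccc(O)c12 | starting material
2 | 8-methoxynaphthalen-1-ol | COc1cccc2cccc(O)c12 | intermediate
3 | 2-bromo-8-methoxynaphthalen-1-ol | COc1cccc2ccc(Br)c(O)c12 | intermediate
4 | 1-(benzyloxy)-2-bromo-8-methoxynaphthalene | COc1cccc2ccc(Br)c(OCc3ccccc3)c12 | intermediate
5 | 2-[1-(benzyloxy)-8-methoxynaphthalen-2-yl]-4,4,5,5-tetramethyl-1,3,2-dioxaborolane | COc1cccc2ccc(B3OC(C)(C)C(C)(C)O3)c(OCc3ccccc3)c12 | intermediate
6 | 4-bromo-8-methoxynaphthalen-1-ol | COc1cccc2c(Br)ccc(O)c12 | intermediate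
7 | 4-[1-(benzyloxy)-8-methoxynaphthalen-2-yl]-8-methoxynaphthalen-1-ol | COc1cccc2ccc(-c3ccc(O)c4c(OC)cccc34)c(OCc3ccccc3)c12 | intermediate
8 | 4-[1-(benzyloxy)-8-methoxynaphthalen-2-yl]-4,8-dimethoxynaphthalen-1(4H)-one (racemic) | COc1cccc2ccc(C3(OC)C=CC(=O)c4c(OC)cccc34)c(OCc3ccccc3)c12 | intermediate
9 | 4-[1-(benzyloxy)-8-methoxynaphthalen-2-yl]-8-methoxy-1-oxo-1,4-dihydronaphthalen-4-ylium (naphthoxenium cation, not isolated) | COc1cccc2ccc([C+]3C=CC(=O)c4c(OC)cccc34)c(OCc3ccccc3)c12 | intermediate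
10 | 4-[1-(benzyloxy)-8-methoxynaphthalen-2-yl]-2-(4-hydroxy-5-methoxynaphthalen-1-yl)-8-methoxynaphthalen-1(2H)-one (racemic keto tautomer, not isolated) | COc1cccc2ccc(C3=CC(c4ccc(O)c5c(OC)cccc45)C(=O)c4c(OC)cccc34)c(OCc3ccccc3)c12 | intermediate
11 | 4-[1-(benzyloxy)-8-methoxynaphthalen-2-yl]-2-(4-hydroxy-5-methoxynaphthalen-1-yl)-8-methoxynaphthalen-1-ol | COc1cccc2ccc(-c3cc(-c4ccc(O)c5c(OC)cccc45)c(O)c4c(OC)cccc34)c(OCc3ccccc3)c12 | intermediate
12 | 2-(4-hydroxy-5-methoxynaphthalen-1-yl)-4-(1-hydroxy-8-methoxynaphthalen-2-yl)-8-methoxynaphthalen-1-ol | COc1cccc2ccc(-c3cc(-c4ccc(O)c5c(OC)cccc45)c(O)c4c(OC)cccc34)c(O)c12 | target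

## Step count and risks

Total step count: 9.
Longest linear sequence: 8 steps (steps 1, 2, 3, 4, 6, 7, 8, 9). Step 5 is a one-step branch from 2.

The three steps most likely to fail:

**Step 8 (the proposed new arylation).** The risks are O-attack followed by a sigmatropic shift to the ortho–ortho isomer, attack through C2 of the nucleophile, or electron transfer from naphthol 2 to cation 9. The fallback uses known chemistry, sets out from 7 and 6, and comes back at 12. Binaphthol 7 is brominated ortho to its free OH (NBS, i-Pr2NH cat., CH2Cl2, 0 °C) to give 4-[1-(benzyloxy)-8-methoxynaphthalen-2-yl]-2-bromo-8-methoxynaphthalen-1-ol F7. In parallel 6 is benzylated (BnBr, K2CO3, DMF) to 1-(benzyloxy)-4-bromo-8-methoxynaphthalene F8, which is borylated (B2pin2, PdCl2(dppf), KOAc, dioxane, 90 °C) to 2-[4-(benzyloxy)-5-methoxynaphthalen-1-yl]-4,4,5,5-tetramethyl-1,3,2-dioxaborolane F9. Suzuki–Miyaura coupling of F7 with F9 (Pd(OAc)2, SPhos, K3PO4, toluene/H2O, 80 °C) gives 4-[1-(benzyloxy)-8-methoxynaphthalen-2-yl]-2-[4-(benzyloxy)-5-methoxynaphthalen-1-yl]-8-methoxynaphthalen-1-ol F10. Hydrogenolysis of both benzyl ethers (H2, Pd/C, EtOAc/MeOH) gives 12.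

**Step 2 (ortho-bromination).** Para-bromination or dibromination may compete. The fallback replaces electrophilic substitution by directed ortho-metalation, sets out from 2, and comes back at 3. Naphthol 2 is protected (MOMCl, i-Pr2NEt, CH2Cl2) as 1-methoxy-8-(methoxymethoxy)naphthalene F1. Lithiation ortho to the stronger directing OMOM group (n-BuLi, TMEDA, Et2O, 0 °C) gives [8-methoxy-1-(methoxymethoxy)naphthalen-2-yl]lithium F2. Quenching with BrCCl2CCl2Br at −78 °C gives 2-bromo-8-methoxy-1-(methoxymethoxy)naphthalene F3. Cleavage of the acetal (HCl, MeOH, 40 °C) gives 3.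

**Step 6 (Suzuki coupling with an unprotected, oxidation-prone 4-bromonaphthol).** The phenoxide may slow oxidative addition or decompose, and boronate 5 may protodeboronate. The fallback protects the naphthol and inverts the polarity of the partners, sets out from 6 and 4, and comes back at 7. Bromonaphthol 6 is protected (MOMCl, i-Pr2NEt, CH2Cl2) as 4-bromo-8-methoxy-1-(methoxymethoxy)naphthalene F4. Miyaura borylation (B2pin2, PdCl2(dppf), KOAc, dioxane, 90 °C) gives 2-[5-methoxy-4-(methoxymethoxy)naphthalen-1-yl]-4,4,5,5-tetramethyl-1,3,2-dioxaborolane F5. Coupling of F5 with bromide 4 (Pd(OAc)2, SPhos, K3PO4, toluene/H2O, 80 °C) gives 1-(benzyloxy)-8-methoxy-2-[5-methoxy-4-(methoxymethoxy)naphthalen-1-yl]naphthalene F6. Acetal cleavage (HCl, MeOH/THF, 40 °C) gives 7.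

## Further compounds

F1 | step 2 | 1-methoxy-8-(methoxymethoxy)naphthalene | COCOc1cccc2cccc(OC)c12
F2 | step 2 | [8-methoxy-1-(methoxymethoxy)naphthalen-2-yl]lithium | [Li]c1ccc2cccc(OC)c2c1OCOC
F3 | step 2 | 2-bromo-8-methoxy-1-(methoxymethoxy)naphthalene | COCOc1c(Br)ccc2cccc(OC)c12
F4 | step 6 | 4-bromo-8-methoxy-1-(methoxymethoxy)naphthalene | COCOc1ccc(Br)c2cccc(OC)c12
F5 | step 6 | 2-[5-methoxy-4-(methoxymethoxy)naphthalen-1-yl]-4,4,5,5-tetramethyl-1,3,2-dioxaborolane | COCOc1ccc(B3OC(C)(C)C(C)(C)O3)c2cccc(OC)c12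
F6 | step 6 | 1-(benzyloxy)-8-methoxy-2-[5-methoxy-4-(methoxymethoxy)naphthalen-1-yl]naphthalene | COc1cccc2ccc(-c3ccc(OCOC)c4c(OC)cccc34)c(OCc3ccccc3)c12
F7 | step 8 | 4-[1-(benzyloxy)-8-methoxynaphthalen-2-yl]-2-bromo-8-methoxynaphthalen-1-ol | COc1cccc2ccc(-c3cc(Br)c(O)c4c(OC)cccc34)c(OCc3ccccc3)c12
F8 | step 8 | 1-(benzyloxy)-4-bromo-8-methoxynaphthalene | COc1cccc2c(Br)ccc(OCc3ccccc3)c12
F9 | step 8 | 2-[4-(benzyloxy)-5-methoxynaphthalen-1-yl]-4,4,5,5-tetramethyl-1,3,2-dioxaborolane | COc1cccc2c(B3OC(C)(C)C(C)(C)O3)ccc(OCc3ccccc3)c12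
F10 | step 8 | 4-[1-(benzyloxy)-8-methoxynaphthalen-2-yl]-2-[4-(benzyloxy)-5-methoxynaphthalen-1-yl]-8-methoxynaphthalen-1-ol | COc1cccc2ccc(-c3cc(-c4ccc(OCc5ccccc5)c5c(OC)cccc45)c(O)c4c(OC)cccc34)c(OCc3ccccc3)c12
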